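**Plan**

- Cuts: first the O–acetyl bond of the side chain. Next the C1 and C4 carbonyl oxygens of quinone ring B, back to the two benzylic CH2 groups of a 3-alkyl-2-tetralone masked as its C2=C3 silyl enol ether. Last, C1–C8a and C4–C4a together.
- Enabling feature: ring A carries oxygen on C5, C6 and C8 and hydrogen on C7, so it is 2-methoxy-1,4-benzoquinone in reduced, methylated form, and the free C=C of that quinone is C4a=C8a. C1–C4, with oxygen on C2 and the chain on C3, are a 2-silyloxy-3-alkylbuta-1,3-diene.
- Forward: the diene is built linearly from the epoxide (alkynylation, hydroiodination, silylation, acylation, enol silylation) and ring A is bought as the quinone. Ring B closes in the cycloaddition, ring A aromatises, ring B is oxidised with O2 last, and the acetate is then set.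
- Stereochemistry: the only stereocentre, the (S) carbinol carbon of the side chain, is that of (S)-propylene oxide. The epoxide is opened at its CH2, and the C–O bond at the stereocentre is never broken.

Key step: step 6

Assumption: bicyclic compounds are numbered like the target (ring B = C1–C4, ring A = C5–C8), and the transient stereocentres of the cycloadduct (C4a, C8a) and of the tetralone (C3) are carried as mixtures and left open in the SMILES because both are erased later.

Step 1
Reactants: 1 (S)-propylene oxide; 2 lithium acetylide–ethylenediamine complex (LiC≡CH·H2NCH2CH2NH2)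
Product: 3 (S)-pent-4-yn-2-ol
Conditions: DMSO, 0 °C → rt; then H2O
Reagents that add atoms: none
Why: SN2 opening of the terminal epoxide by the acetylide at the unsubstituted CH2 (epoxide alkynylation) leaves the C–O bond at the stereocentre untouched, so the (S) configuration of 1 is carried into 3.

Step 2
Reactants: 3 (S)-pent-4-yn-2-ol
Product: 4 (S)-4-iodopent-4-en-2-ol
Conditions: NaI, Me3SiCl, H2O, MeCN, 0 °C → rt
Reagents that add atoms: sodium iodide, [Na+].[I-]
Why: HI generated in the flask adds once to the terminal alkyne in the Markovnikov sense (alkyne hydroiodination), which places iodine on the internal carbon while the remote carbinol centre takes no part.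

Step 3
Reactants: 4 (S)-4-iodopent-4-en-2-ol
Product: 5 (S)-tert-butyl[(4-iodopent-4-en-2-yl)oxy]dimethylsilane
Conditions: TBSCl, imidazole, DMF, rt
Reagents that add atoms: tert-butyldimethylsilyl chloride (TBSCl), CC(C)(C)[Si](C)(C)Cl
Why: Imidazole-promoted silylation of a secondary alcohol reacts only at the O–H bond, so configuration is retained and the hydroxyl is masked against the organolithium, the strong base and the oxidant still to come.

Step 4
Reactants: 5 (S)-tert-butyl[(4-iodopent-4-en-2-yl)oxy]dimethylsilane; 6 N-methoxy-N-methylacetamide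
Product: 9 (S)-5-(tert-butyldimethylsilyloxy)-3-methylidenehexan-2-one, via vinyllithium 7 (not isolated), via tetrahedral lithium adduct 8 (not isolated)
Conditions: t-BuLi (2.1 equiv), Et2O, −78 °C; 6, −78 → 0 °C; cannulated into cold 0.5 M HCl
Reagents that add atoms: none
Why: Iodine–lithium exchange gives the 1,1-disubstituted vinyllithium, its addition to the amide stops at the chelated tetrahedral adduct (Weinreb ketone synthesis), and the inverse acidic quench protonates the released amine before it can add to the new enone.

Step 5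
Reactants: 9 (S)-5-(tert-butyldimethylsilyloxy)-3-methylidenehexan-2-one
Product: 10 (S)-2-(tert-butyldimethylsilyloxy)-3-[2-(tert-butyldimethylsilyloxy)propyl]buta-1,3-diene
Conditions: TBSOTf, Et3N, CH2Cl2, 0 °C
Reagents that add atoms: tert-butyldimethylsilyl trifluoromethanesulfonate (TBSOTf), CC(C)(C)[Si](C)(C)OS(=O)(=O)C(F)(F)F
Why: Soft enolisation with a silyl triflate and a tertiary amine (silyl enol ether formation) can remove a proton only from the methyl group, the sole enolisable position of 9, and should therefore give the 2-silyloxydiene as one regioisomer.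

Step 6
Reactants: 10 (S)-2-(tert-butyldimethylsilyloxy)-3-[2-(tert-butyldimethylsilyloxy)propyl]buta-1,3-diene; 11 2-methoxy-1,4-benzoquinone
Product: 13 2-(tert-butyldimethylsilyloxy)-3-[(S)-2-(tert-butyldimethylsilyloxy)propyl]-6-methoxy-1,4-dihydronaphthalene-5,8-diol, via cis-fused enedione cycloadduct 12 (not isolated)
Conditions: toluene, 70 °C, Ar (10 in slight excess); then Et3N (cat.), rt
Reagents that add atoms: none
Why: The step is a thermal, normal-electron-demand Diels–Alder reaction in which the HOMO of donor-substituted diene 10 and the LUMO of quinone 11 merge in a concerted, asynchronous, suprafacial (4+2) process that forms C1–C8a and C4–C4a, the closest known reaction type being the cycloaddition of 2-silyloxybuta-1,3-dienes to alkoxy-1,4-benzoquinones. Ring B, the only ring formed, closes as a six-membered carbocycle by this intermolecular (4+2) annulation across the bond that becomes C4a–C8a. The only new stereocentres, C4a and C8a of 12, are cis because the addition is suprafacial, form on both faces because the (S) centre is remote, and vanish when catalytic Et3N enolises the enedione to the aromatic 5,8-diol, so that 13 should be a single stereoisomer. Site selectivity is secured by the substrate, since the C6=C7 bond of 11 is a vinylogous ester that is electron-rich and more hindered and therefore leaves the unsubstituted C=C as the dienophile. Regioselectivity requires the nucleophilic diene terminus C1, the CH2 of the enol ether where the silyloxy donor outweighs the weaker opposing push of the 3-alkyl group, to bond to C8a, which is the β-carbon of the C5 carbonyl and the more electrophilic site because methoxy donation through C6=C7 damps the C8 carbonyl. Lewis acids are left out because a monodentate one would bind the more basic C8 carbonyl and turn this bias around, and any of them could divert the silyl enol ether into Mukaiyama–Michael addition.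

Step 7
Reactants: 13 2-(tert-butyldimethylsilyloxy)-3-[(S)-2-(tert-butyldimethylsilyloxy)propyl]-6-methoxy-1,4-dihydronaphthalene-5,8-diol
Product: 14 2-(tert-butyldimethylsilyloxy)-3-[(S)-2-(tert-butyldimethylsilyloxy)propyl]-5,6,8-trimethoxy-1,4-dihydronaphthalene
Conditions: MeI, K2CO3, degassed DMF, rt, Ar
Reagents that add atoms: iodomethane, CI
Why: Double Williamson O-methylation of the hydroquinone runs under oxygen-free, aprotic and weakly basic conditions, in which the hindered tetrasubstituted TBS enol ether and the alkyl TBS ether should both persist.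

Step 8
Reactants: 14 2-(tert-butyldimethylsilyloxy)-3-[(S)-2-(tert-butyldimethylsilyloxy)propyl]-5,6,8-trimethoxy-1,4-dihydronaphthalene
Product: 15 3-[(S)-2-(tert-butyldimethylsilyloxy)propyl]-5,6,8-trimethoxy-3,4-dihydronaphthalen-2(1H)-one (both C3 epimers)
Conditions: TBAF (1.05 equiv), AcOH (1.1 equiv), THF, −20 → 0 °C, Ar
Reagents that add atoms: none
Why: In this buffered fluoride desilylation the enol silyl ether releases a stabilised tetralone enolate as leaving group and is therefore cleaved far faster than the secondary alkyl TBS ether, and the new C3 centre needs no control because step 9 makes it sp2.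

Step 9
Reactants: 15 3-[(S)-2-(tert-butyldimethylsilyloxy)propyl]-5,6,8-trimethoxy-3,4-dihydronaphthalen-2(1H)-one
Product: 16 3-[(S)-2-(tert-butyldimethylsilyloxy)propyl]-2-hydroxy-5,6,8-trimethoxy-1,4-naphthoquinone
Conditions: KOtBu, O2 (1 atm), t-BuOH–THF, rt; then 1 M HCl
Reagents that add atoms: dioxygen, O=O
Why: In the base-mediated autoxidation of a tetralone the benzylic enolate takes up O2 at C1, the resulting 1,2-dione aromatises to the naphthalenediolate and is oxygenated again at C4, and the product is held as its unreactive hydroxyquinone anion while the TBS ether tolerates alkoxide.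

Step 10
Reactants: 16 3-[(S)-2-(tert-butyldimethylsilyloxy)propyl]-2-hydroxy-5,6,8-trimethoxy-1,4-naphthoquinone
Product: 17 2-hydroxy-3-[(S)-2-hydroxypropyl]-5,6,8-trimethoxy-1,4-naphthoquinone
Conditions: 48% aq. HF, MeCN, 0 °C → rt
Reagents that add atoms: none
Why: Acidic fluoride desilylation breaks only the Si–O bond, so configuration is retained, and it is too mild to ionise the secondary alcohol or to dehydrate it onto the quinone hydroxyl.

Step 11
Reactants: 17 2-hydroxy-3-[(S)-2-hydroxypropyl]-5,6,8-trimethoxy-1,4-naphthoquinone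
Product: 19 3-[(S)-2-acetoxypropyl]-2-hydroxy-5,6,8-trimethoxy-1,4-naphthoquinone (CNP0321270.1), via diacetate 18 (not isolated)
Conditions: Ac2O, pyridine, DMAP (cat.), CH2Cl2, 0 °C → rt; then MeOH, rt
Reagents that add atoms: acetic anhydride, CC(=O)OC(C)=O
Why: DMAP-catalysed acylation esterifies both hydroxyls at oxygen with retention, and the C2 quinonyl acetate, a vinylogous mixed anhydride with a leaving group about as acidic as a carboxylic acid, is then removed by DMAP-catalysed methanolysis that leaves the ordinary secondary acetate alone.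

**Compound list**

1 | (S)-propylene oxide | C[C@H]1CO1 | starting material
2 | lithium acetylide–ethylenediamine complex | [Li]C#C.NCCN | starting material
3 | (S)-pent-4-yn-2-ol | C[C@H](O)CC#C | intermediate
4 | (S)-4-iodopent-4-en-2-ol | C=C(I)C[C@H](C)O | intermediate
5 | (S)-tert-butyl[(4-iodopent-4-en-2-yl)oxy]dimethylsilane | C=C(I)C[C@H](C)O[Si](C)(C)C(C)(C)C | intermediate
6 | N-methoxy-N-methylacetamide | CC(=O)N(C)OC | starting material
7 | (S)-[4-(tert-butyldimethylsilyloxy)pent-1-en-2-yl]lithium | [Li]C(=C)C[C@H](C)O[Si](C)(C)C(C)(C)C | intermediate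
8 | lithium alkoxide of the tetrahedral adduct of 7 and 6 (carbinolamine carbon undefined) | CC(O[Li])(N(C)OC)C(=C)C[C@H](C)O[Si](C)(C)C(C)(C)C | intermediate
9 | (S)-5-(tert-butyldimethylsilyloxy)-3-methylidenehexan-2-one | CC(=O)C(=C)C[C@H](C)O[Si](C)(C)C(C)(C)C | intermediate
10 | (S)-2-(tert-butyldimethylsilyloxy)-3-[2-(tert-butyldimethylsilyloxy)propyl]buta-1,3-diene | C=C(O[Si](C)(C)C(C)(C)C)C(=C)C[C@H](C)O[Si](C)(C)C(C)(C)C | intermediate
11 | 2-methoxy-1,4-benzoquinone | COC1=CC(=O)C=CC1=O | starting material
12 | cis-fused 2-(tert-butyldimethylsilyloxy)-3-[(S)-2-(tert-butyldimethylsilyloxy)propyl]-6-methoxy-1,4,4a,8a-tetrahydronaphthalene-5,8-dione (both facial diastereomers) | COC1=CC(=O)C2CC(O[Si](C)(C)C(C)(C)C)=C(C[C@H](C)O[Si](C)(C)C(C)(C)C)CC2C1=O | intermediate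
13 | 2-(tert-butyldimethylsilyloxy)-3-[(S)-2-(tert-butyldimethylsilyloxy)propyl]-6-methoxy-1,4-dihydronaphthalene-5,8-diol | COc1cc(O)c2c(c1O)CC(C[C@H](C)O[Si](C)(C)C(C)(C)C)=C(O[Si](C)(C)C(C)(C)C)C2 | intermediate
14 | 2-(tert-butyldimethylsilyloxy)-3-[(S)-2-(tert-butyldimethylsilyloxy)propyl]-5,6,8-trimethoxy-1,4-dihydronaphthalene | COc1cc(OC)c2c(c1OC)CC(C[C@H](C)O[Si](C)(C)C(C)(C)C)=C(O[Si](C)(C)C(C)(C)C)C2 | intermediate
15 | 3-[(S)-2-(tert-butyldimethylsilyloxy)propyl]-5,6,8-trimethoxy-3,4-dihydronaphthalen-2(1H)-one (both C3 epimers) | COc1cc(OC)c2c(c1OC)CC(C[C@H](C)O[Si](C)(C)C(C)(C)C)C(=O)C2 | intermediate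
16 | 3-[(S)-2-(tert-butyldimethylsilyloxy)propyl]-2-hydroxy-5,6,8-trimethoxy-1,4-naphthoquinone | COc1cc(OC)c2c(c1OC)C(=O)C(C[C@H](C)O[Si](C)(C)C(C)(C)C)=C(O)C2=O | intermediate
17 | 2-hydroxy-3-[(S)-2-hydroxypropyl]-5,6,8-trimethoxy-1,4-naphthoquinone | COc1cc(OC)c2c(c1OC)C(=O)C(C[C@H](C)O)=C(O)C2=O | intermediate
18 | 2-acetoxy-3-[(S)-2-acetoxypropyl]-5,6,8-trimethoxy-1,4-naphthoquinone | COc1cc(OC)c2c(c1OC)C(=O)C(C[C@H](C)OC(C)=O)=C(OC(C)=O)C2=O | intermediate
19 | 3-[(S)-2-acetoxypropyl]-2-hydroxy-5,6,8-trimethoxy-1,4-naphthoquinone (CNP0321270.1) | COc1cc(OC)c2c(c1OC)C(=O)C(C[C@H](C)OC(C)=O)=C(O)C2=O | target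

Total step count: 11. Longest linear sequence: 11 steps, from 1 to 19.

**Steps most likely to fail**

Step 6. The orientation of addition may be controlled only weakly, with C1 bonding partly to C4a instead of C8a. The hydroquinone may also be oxidised by quinone that has not yet reacted.
- The fallback sets out from 10 and lets a halogen fix the orientation.
- 5-Bromovanillin is taken by Dakin oxidation (H2O2, aq. NaOH) to 2-bromo-6-methoxybenzene-1,4-diol F1. FeCl3 then gives 2-bromo-6-methoxy-1,4-benzoquinone F2, in which bromine sits on the carbon that becomes C4a.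
- Diene 10 should add to the bromo-substituted C=C with its nucleophilic terminus at the unsubstituted carbon. This is the established directing effect of halogen in haloquinone Diels–Alder reactions, and here it reinforces the carbonyl bias. The product is the 4a-bromo cycloadduct F3.
- Et3N removes HBr to give 2-(tert-butyldimethylsilyloxy)-3-[(S)-2-(tert-butyldimethylsilyloxy)propyl]-6-methoxy-1,4-dihydronaphthalene-5,8-dione F4.
- Prompt reduction with Na2S2O4 (THF–H2O) leads back to the route at 13.

Step 9. The oxygenation may run past the hydroxyquinone, through ring cleavage or chain degradation by the peroxide that is formed. It may also stall before oxygen reaches C4, which is crowded by the C5 methoxy group.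
- The fallback sets out from 15 and brings in the two oxygens by separate ionic steps.
- Riley oxidation with SeO2 (dioxane, reflux) attacks the doubly activated C1 methylene. After tautomerisation and dehydrogenation it should give 3-[(S)-2-(tert-butyldimethylsilyloxy)propyl]-5,6,8-trimethoxy-1,2-naphthoquinone F5.
- Thiele–Winter acetoxylation (Ac2O, BF3·OEt2) adds acetate at C4. It also exchanges the silyl ether for an acetate at oxygen, without touching the C–O bond of the stereocentre. The product is 1,2,4-triacetoxy-3-[(S)-2-acetoxypropyl]-5,6,8-trimethoxynaphthalene F6.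
- Methanolysis of all four esters (K2CO3, MeOH) frees 3-[(S)-2-hydroxypropyl]-5,6,8-trimethoxynaphthalene-1,2,4-triol F7.
- Air oxidises F7 in the same flask, and the route is rejoined at 17, so steps 9 and 10 are bypassed.

Step 7. Phenoxide may take the silyl group from the enol oxygen, which would expose the tetralone enolate to C-methylation at C1. Traces of air may also oxidise the hydroquinone.
- The fallback sets out from 5 and exchanges the mask of the C2 ketone for a base-inert alkyl enol ether.
- Stille coupling of 5 with tributyl(1-ethoxyvinyl)stannane (Pd(PPh3)4, CuI, DMF) gives (S)-2-ethoxy-3-[2-(tert-butyldimethylsilyloxy)propyl]buta-1,3-diene F8.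
- Cycloaddition with 11 under the conditions of step 6 gives the cis-fused 2-ethoxy cycloadduct F9. Enolisation then gives 3-[(S)-2-(tert-butyldimethylsilyloxy)propyl]-2-ethoxy-6-methoxy-1,4-dihydronaphthalene-5,8-diol F10.
- MeI and K2CO3 give 3-[(S)-2-(tert-butyldimethylsilyloxy)propyl]-2-ethoxy-5,6,8-trimethoxy-1,4-dihydronaphthalene F11.
- Oxalic acid in wet THF hydrolyses only the enol ether, and the route is rejoined at 15.

**Further compounds**

F1 | step 6 | 2-bromo-6-methoxybenzene-1,4-diol | COc1cc(O)cc(Br)c1O
F2 | step 6 | 2-bromo-6-methoxy-1,4-benzoquinone | COC1=CC(=O)C=C(Br)C1=O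
F3 | step 6 | 4a-bromo-2-(tert-butyldimethylsilyloxy)-3-[(S)-2-(tert-butyldimethylsilyloxy)propyl]-6-methoxy-1,4,4a,8a-tetrahydronaphthalene-5,8-dione (ring-fusion centres undefined) | COC1=CC(=O)C2CC(O[Si](C)(C)C(C)(C)C)=C(C[C@H](C)O[Si](C)(C)C(C)(C)C)CC2(Br)C1=O
F4 | step 6 | 2-(tert-butyldimethylsilyloxy)-3-[(S)-2-(tert-butyldimethylsilyloxy)propyl]-6-methoxy-1,4-dihydronaphthalene-5,8-dione | COC1=CC(=O)C2=C(C1=O)CC(C[C@H](C)O[Si](C)(C)C(C)(C)C)=C(O[Si](C)(C)C(C)(C)C)C2
F5 | step 9 | 3-[(S)-2-(tert-butyldimethylsilyloxy)propyl]-5,6,8-trimethoxy-1,2-naphthoquinone | COc1cc(OC)c2c(c1OC)C=C(C[C@H](C)O[Si](C)(C)C(C)(C)C)C(=O)C2=O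
F6 | step 9 | 1,2,4-triacetoxy-3-[(S)-2-acetoxypropyl]-5,6,8-trimethoxynaphthalene | COc1cc(OC)c2c(OC(C)=O)c(OC(C)=O)c(C[C@H](C)OC(C)=O)c(OC(C)=O)c2c1OC
F7 | step 9 | 3-[(S)-2-hydroxypropyl]-5,6,8-trimethoxynaphthalene-1,2,4-triol | COc1cc(OC)c2c(O)c(O)c(C[C@H](C)O)c(O)c2c1OC
F8 | step 7 | (S)-2-ethoxy-3-[2-(tert-butyldimethylsilyloxy)propyl]buta-1,3-diene | C=C(OCC)C(=C)C[C@H](C)O[Si](C)(C)C(C)(C)C
F9 | step 7 | cis-fused 3-[(S)-2-(tert-butyldimethylsilyloxy)propyl]-2-ethoxy-6-methoxy-1,4,4a,8a-tetrahydronaphthalene-5,8-dione (ring-fusion centres undefined) | COC1=CC(=O)C2CC(OCC)=C(C[C@H](C)O[Si](C)(C)C(C)(C)C)CC2C1=O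
F10 | step 7 | 3-[(S)-2-(tert-butyldimethylsilyloxy)propyl]-2-ethoxy-6-methoxy-1,4-dihydronaphthalene-5,8-diol | COc1cc(O)c2c(c1O)CC(C[C@H](C)O[Si](C)(C)C(C)(C)C)=C(OCC)C2
F11 | step 7 | 3-[(S)-2-(tert-butyldimethylsilyloxy)propyl]-2-ethoxy-5,6,8-trimethoxy-1,4-dihydronaphthalene | COc1cc(OC)c2c(c1OC)CC(C[C@H](C)O[Si](C)(C)C(C)(C)C)=C(OCC)C2
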